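**Retrosynthetic overview**
1. The target is a 2-acyl-4-hydroxycyclohexane-1,3-dione (shown as one enol). Both ring C–C bonds to the acyl-bearing carbon are cut in a polyketide-type double Claisen ([5+1]).
2. This gives methyl ketone 8 (all side-chain carbons plus the future ring C2) and the C5 unit 9, an (S)-2-oxyglutarate from the L-glutamic acid pool that already carries the C–OH stereocentre.
3. The only ring is formed last, in one flask: crossed Claisen to a linear 5,7-dioxo ester, then Dieckmann C-acylation, the same closure the polyketide pathway is thought to use.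
4. Ketone 8 comes from acid 6 and MeLi. Acid 6 comes from a Z-selective Wittig reaction of the ylide of 12-bromododecanoic acid with (E)-crotonaldehyde, which sets 12Z and carries 14E.

Assumption: the target SMILES is one enol tautomer of the β-triketone and the route delivers that compound; 1, 2, 4 and 9 are taken as catalogue chemicals.

**Step 1**
Reactants: 1 12-bromododecanoic acid; 2 triphenylphosphine
Product: 3 (11-carboxyundecyl)triphenylphosphonium bromide
Conditions: PPh3 (1.05 equiv), MeCN, reflux, 36 h; triturate with Et2O, dry under vacuum
Reagents that add atoms: none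
Why: SN2 quaternisation of PPh3 by a primary alkyl bromide (phosphonium salt formation), in which the free acid is inert and all atoms of both reactants end up in the salt.

**Step 2**
Reactants: 3 (11-carboxyundecyl)triphenylphosphonium bromide; 4 (E)-but-2-enal
Product: 6 (12Z,14E)-hexadeca-12,14-dienoic acid, via ylide carboxylate 5 (not isolated)
Conditions: NaHMDS (2.05 equiv), THF, −78 → 0 °C; then 4 (1.2 equiv), −78 °C → rt; 1 M HCl to pH 3; minor 12E isomer removed on AgNO3–silica
Reagents that add atoms: none
Why: Salt-free Wittig olefination of a non-stabilised ylide with an enal passes through an early cis-selective [2+2] transition state, so the new C12=C13 bond is formed Z (typically ≥ 9:1) while the E double bond of crotonaldehyde is carried over untouched.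

**Step 3**
Reactants: 6 (12Z,14E)-hexadeca-12,14-dienoic acid
Product: 8 (13Z,15E)-heptadeca-13,15-dien-2-one, via dilithium gem-diolate 7 (not isolated)
Conditions: MeLi (2.4 equiv), THF/Et2O, 0 °C → rt, 2 h; inverse quench into ice-cold 1 M HCl
Reagents that add atoms: methyllithium, [Li]C
Why: Addition of MeLi to the lithium carboxylate stops at the tetrahedral dilithium gem-diolate, which releases the methyl ketone only on acidic quench, so no tertiary alcohol forms and the diene is not touched.

**Step 4**
Reactants: 8 (13Z,15E)-heptadeca-13,15-dien-2-one; 9 ethyl (S)-5-oxotetrahydrofuran-2-carboxylate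
Product: 12 (6S)-3,6-dihydroxy-2-[(12Z,14E)-hexadeca-12,14-dienoyl]cyclohex-2-en-1-one (CNP0144157.1), via sodium oxido diester 10 (not isolated), via linear dioxo ester dianion 11 (not isolated)
Conditions: 9 (1.5 equiv), NaOEt (1.5 equiv), THF, 0 °C, 30 min; NaH (3.5 equiv); 8 (1.0 equiv) added over 2 h at 55 °C, then reflux 6 h; ice-cold 1 M HCl to pH 2, EtOAc; acid-washed silica
Reagents that add atoms: none
Why: Proposed new method: a thermodynamically driven crossed Claisen/Dieckmann [5+1] annulation. The sodium enolate of 8 is acylated on its methyl side (the only acylation product that can be stored as a stable diketonate) by the remote C5 ester of 10, giving 11. The central carbon of 11 then attacks the Na-chelated C1 ester 6-exo-trig, the same C-acylation of a 5,7-dioxoacyl chain that closes the ring in the polyketide pathway. The β-triketone (pKa about 4) is deprotonated as it forms, which pulls the reversible ester, lactone and retro-Claisen equilibria towards 12; a first acylation at C1 instead converges on the same ring. The stereocentre is not created but imported from 9, and it is shielded from enolisation throughout because its oxygen is an alkoxide, so removing the adjacent C–H would need a vicinal dianion. Closest known reactions: NaH-mediated acylation of methyl ketones with esters to β-diketones, Dieckmann closure of δ-keto esters to cyclohexane-1,3-diones, and the Lacey–Dieckmann closure of β-ketoamide anions onto α-stereogenic esters to 3-acyltetramic acids.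

**Compound list**
1 | 12-bromododecanoic acid | OC(=O)CCCCCCCCCCCBr | starting material
2 | triphenylphosphine | c1ccc(cc1)P(c1ccccc1)c1ccccc1 | starting material
3 | (11-carboxyundecyl)triphenylphosphonium bromide | OC(=O)CCCCCCCCCCC[P+](c1ccccc1)(c1ccccc1)c1ccccc1.[Br-] | intermediate
4 | (E)-but-2-enal (crotonaldehyde) | C/C=C/C=O | starting material
5 | sodium 12-(triphenyl-λ5-phosphanylidene)dodecanoate (ylide carboxylate) | [Na+].[O-]C(=O)CCCCCCCCCCC=P(c1ccccc1)(c1ccccc1)c1ccccc1 | intermediate (not isolated)
6 | (12Z,14E)-hexadeca-12,14-dienoic acid | C/C=C/C=C\CCCCCCCCCCC(=O)O | intermediate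
7 | dilithium (13Z,15E)-heptadeca-13,15-diene-2,2-diolate | C/C=C/C=C\CCCCCCCCCCC(C)([O-])[O-].[Li+].[Li+] | intermediate (not isolated)
8 | (13Z,15E)-heptadeca-13,15-dien-2-one | C/C=C/C=C\CCCCCCCCCCC(C)=O | intermediate
9 | ethyl (S)-5-oxotetrahydrofuran-2-carboxylate | CCOC(=O)[C@@H]1CCC(=O)O1 | starting material
10 | sodium (S)-1,5-diethoxy-1,5-dioxopentan-2-olate (sodium alkoxide of diethyl (S)-2-hydroxyglutarate) | CCOC(=O)CC[C@H]([O-])C(=O)OCC.[Na+] | intermediate (not isolated)
11 | disodium salt (alkoxide and diketonate) of ethyl (2S,18Z,20E)-2-hydroxy-5,7-dioxodocosa-18,20-dienoate | C/C=C/C=C\CCCCCCCCCCC(=O)[CH-]C(=O)CC[C@H]([O-])C(=O)OCC.[Na+].[Na+] | intermediate (not isolated)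
12 | (6S)-3,6-dihydroxy-2-[(12Z,14E)-hexadeca-12,14-dienoyl]cyclohex-2-en-1-one | C/C=C/C=C\CCCCCCCCCCC(=O)C1=C(O)CC[C@H](O)C1=O | target

**Totals**
Total step count: 4. Longest linear sequence: 4 (1 → 3 → 6 → 8 → 12; 9 enters as purchased).

**Three steps most likely to fail**

Step 4 (highest risk). The one-flask double Claisen may stall at the diketone stage, give oligoesters, or close slowly onto the α-oxido ester. The fallback sets out from 8 and comes back at 12. The kinetic lithium enolate of 8 (LDA, THF, −78 °C, two equivalents so that the second takes up the acidic product) is C-acylated at −78 °C with commercial (S)-5-oxotetrahydrofuran-2-carbonyl chloride F1, which can react only at the acid chloride. This gives the isolable β-diketone (5S)-5-[(14Z,16E)-3-oxooctadeca-14,16-dienoyl]oxolan-2-one F2. Treating F2 with NaOMe in MeOH (0 → 40 °C) opens the lactone to methyl (4S,18Z,20E)-4-hydroxy-5,7-dioxodocosa-18,20-dienoate F3, not isolated. Its diketonate closes by Dieckmann C-acylation onto the now ordinary methyl ester, and acidification gives 12. This fixes the site of the first acylation, separates the two C–C bond formations, and moves the ring closure from an α-oxido ester to an unhindered ester.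

Step 2. The Wittig reaction may give too much 12E isomer, or an inseparable mixture. The fallback sets out from 4 and comes back at 6, and builds the diene by alkyne semi-reduction instead. Corey–Fuchs homologation of 4 (CBr4, PPh3, CH2Cl2, 0 °C) gives (E)-1,1-dibromopenta-1,3-diene F4. n-BuLi (2.1 equiv, THF, −78 °C) converts F4 into lithium (E)-pent-3-en-1-yn-1-ide F5. F5 is alkylated in THF/DMPU with the pre-formed lithium salt of commercial 11-bromoundecanoic acid F6 to give (E)-hexadec-14-en-12-ynoic acid F7. Semi-reduction of the conjugated triple bond with activated Zn(Cu/Ag) in MeOH/H2O then delivers 6 with the Z bond set by syn hydrogen delivery.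

Step 3. MeLi may over-add to the tertiary alcohol or leave unreacted carboxylate. The fallback sets out from 6 and comes back at 8. Acid 6 is converted (CDI, then MeNHOMe·HCl, CH2Cl2) into (12Z,14E)-N-methoxy-N-methylhexadeca-12,14-dienamide F8. MeMgBr (THF, 0 °C) adds once to F8 and gives 8 on aqueous work-up.

**Further compounds**
F1 | step 4 | (S)-5-oxotetrahydrofuran-2-carbonyl chloride | O=C(Cl)[C@@H]1CCC(=O)O1
F2 | step 4 | (5S)-5-[(14Z,16E)-3-oxooctadeca-14,16-dienoyl]oxolan-2-one | C/C=C/C=C\CCCCCCCCCCC(=O)CC(=O)[C@@H]1CCC(=O)O1
F3 | step 4 | methyl (4S,18Z,20E)-4-hydroxy-5,7-dioxodocosa-18,20-dienoate | C/C=C/C=C\CCCCCCCCCCC(=O)CC(=O)[C@@H](O)CCC(=O)OC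
F4 | step 2 | (E)-1,1-dibromopenta-1,3-diene | C/C=C/C=C(Br)Br
F5 | step 2 | lithium (E)-pent-3-en-1-yn-1-ide | [Li]C#C/C=C/C
F6 | step 2 | 11-bromoundecanoic acid | OC(=O)CCCCCCCCCCBr
F7 | step 2 | (E)-hexadec-14-en-12-ynoic acid | C/C=C/C#CCCCCCCCCCCC(=O)O
F8 | step 3 | (12Z,14E)-N-methoxy-N-methylhexadeca-12,14-dienamide | C/C=C/C=C\CCCCCCCCCCC(=O)N(C)OC
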